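## The problem

The target (30) shares one benzene ring (ring B) between two oxygen heterocycles. Ring B is fused to a 2,3-dihydrobenzofuran (O1', C2', C3') and carries at C5' the C2 carbon of an oxolane (O1, C2 to C5).

- **Oxolane stereocentres.** The three contiguous centres are (2R,3R,4S). The ring-B aryl group at C2, the hydroxymethyl group at C3 and the guaiacylmethyl group at C4 all lie on one face. C4 is a fully substituted carbinol whose hydroxyl points to the other face.
- **Dihydrobenzofuran stereocentres.** The ring is the cis (2'R,3'R) isomer, the less stable arrangement of aryl and hydroxymethyl groups.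
- **Control.** An aromatic ring separates the two arrays, so neither can steer the other and each needs its own source of absolute configuration. Within the oxolane, C2 and C3 can be set together and C3 can then direct C4.
- **Sensitive groups.** C2 and C2' are benzylic ether carbons para to an oxygen substituent. Protic or Lewis acids ionise them and would drain both cis arrangements to trans. A carbonyl group at C3' would be epimerised by base, and the two phenols must stay masked until the end.
- **Enabling feature.** C4 bears a hydroxyl, the benzylic methylene C7'' and the ring methylene C5. If C5 is raised to a lactone carbonyl, C4 becomes an enolate carbon and C4=C7'' an exocyclic acceptor. An aryl nucleophile can then be added at C7'' and an oxygen electrophile at C4 in one operation, on the face left open by the C3 substituent.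

## Retrosynthesis

**Protecting groups (30 from 29 from 28).** The phenols are carried as benzyl ethers and the two primary alcohols as tert-butyldimethylsilyl ethers. Fluoride and then neutral hydrogenolysis remove them without acid. No skeletal bond is cut.

**O1–C5 (28 from 27, 26 and 25).** The oxolane is opened at O1–C5, not at O1–C2. Closing at C2 would need a benzylic leaving group on an electron-rich ring, would pass through a cation and would give the trans ring. Closing at C5 is a displacement at a primary sulfonate (27) by the C2 hydroxyl of triol 26, which leaves C2 untouched. Triol 26 is the reduction product of lactone 25, so C5 becomes a carbonyl carbon. The forward closure needs only selective sulfonylation of the primary alcohol.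

**C7''–aryl and C4–O (25 from 21 and 23).** Both bonds at the quaternary carbinol are cut together. This gives the α-methylene lactone 21 and the aryl Grignard reagent 23. The neighbouring option, adding a benzyl nucleophile to a C4 ketone, would bring the benzyl group in anti to the C3 substituent and give the wrong C4 epimer. Here the oxygen comes in anti, so the benzyl group ends cis. Lactone 21 lacks one aryl ring and the C4 stereocentre. The forward step needs 1,4-addition and oxygen transfer to one enolate face.

**C2–C3 and the acyl C–O bond (21 from 14 and 19).** Lactone 21 is cut to aldehyde 14 and the 2-(methoxycarbonyl)allylboronate 19. Allylboration sets C2 and C3 in one step and the borate 20 lactonises in the flask. An aldol route would need separate α-methylenation. The cis relation comes from the boronate geometry, in which CH2OTBS is cis to CH2B. The absolute sense must come from a chiral catalyst because the stereocentres of 14 are too remote.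

**Boronate 19 (from 18, 17, 15 and 16).** The boronate is cut at C–B by SN2' borylation of acetate 18. This goes back to the Morita–Baylis–Hillman adduct 17 of silyloxyacetaldehyde 15 and methyl acrylate 16. The addition–elimination places the C3 substituent trans to the ester, which is the geometry required. Hydrometalation of an alkynoate would give the other isomer.

**Functional groups on ring B (14 from 12, 11 and 10).** The aldehyde is masked as an aryl bromide (12) and the silyloxymethyl group as the ester of 10. The bromide survives the carbenoid and hydride steps and is exchanged for lithium only when needed.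

**C2'–C3' (10 from 9).** The dihydrofuran ring is cut between C2' and C3' to the aryl diazoacetate 9. Intramolecular carbenoid insertion into the benzylic ether C–H bond forms the ring and both stereocentres at once and gives the cis ester kinetically. Closing the ring at O1'–C2' instead would need an ionisable benzylic leaving group.

**Diazo ester 9 and the Grignard reagent (9 from 7, 5, 2 and 4; 23 from 22).** The diazo group comes from keto ester 7 by way of its tosylhydrazone. Keto ester 7 comes from iodide 5 by iodine–magnesium exchange and acylation. Iodide 5 comes from phenol 2 and benzylic chloride 4 by ether synthesis. Phenol 2 is made from 4-bromo-2-methoxyphenol 1 and chloride 4 from the commercial alcohol 3. The same phenol 1 gives bromide 22 and Grignard reagent 23.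

## Roads not taken

**Alternative 1:** The dihydrofuran ring is cut at O1'–C2'. The syn hydroxy phenol A1 would come from an oxazolidinone-controlled aldol reaction and reduction. PPh3 and diisopropyl azodicarboxylate would then close it with inversion at C2' to the cis dihydrobenzofuran A2.
- Merits: the absolute and relative configuration rest on a highly predictable auxiliary, and no diazo compound or rhodium is needed.
- Weak points: C2' of A1 is a benzylic carbinol on a dioxygenated ring, so its oxyphosphonium ion can ionise or eliminate. The tosylate on the guaiacyl oxygen of A1 is there to slow this. It then has to be exchanged before an aryl Grignard reagent is used. Reaching A1 takes about five steps, where steps 5 and 6 take 7 to 10 in two.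
- Comparison: this road is better in the certainty of absolute configuration. The chosen plan sets against it a shorter sequence and a ring closure with no ionisable leaving group at C2'. The oxolane would still need the chosen key step.

**Alternative 2:** The same C2'–C3' bond is cut, but last. The diazo ester A3, carrying the finished and protected oxolane, would be treated with Rh2(S-PTTL)4, dirhodium tetrakis[N-phthaloyl-(S)-tert-leucinate], to give A4.
- Merits: the labile cis dihydrobenzofuran would exist only for the final steps. The oxolane centres could be set on an achiral aldehyde, where enantiomeric purity is easy to measure and upgrade. In these two respects it is as good as or better than the chosen plan.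
- Weak points: the glyoxylate or acetate handle for the diazo group cannot pass through the Grignard and hydride steps, so it must be installed late on a valuable intermediate. The tertiary alcohol needs an extra silyl group against O–H insertion. The carbenoid would meet many competing sites (ether C–H bonds of the oxolane, silyl ether methylenes, three electron-rich arenes). The ester of A4 would have to be reduced late.
- Comparison: the chosen plan runs the identical insertion at step 6 on a small substrate close to precedent and keeps the late steps to routine reactions.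

**Alternative 3:** The ring is cut at C3'–C3a' by ring contraction. Irradiation of the 3-diazoflavanone A5 in methanol would trigger a Wolff rearrangement, and the ketene would be trapped as the ester A6, which is the same compound as 10.
- Merits: it is metal-free and ends at an intermediate of the chosen route. C2' would be carried over from the flavanone.
- Weak points: flavanones racemise by reversible opening to the chalcone under the basic conditions of diazo transfer. Enantioselective access to this substitution pattern is not routine. The C3' configuration depends on the face of protonation after methanol adds to the ketene, so a cis/trans mixture is likely. Several steps are needed to reach what step 6 makes in one.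
- Comparison: it remains a possible substitute for steps 4 to 6. The chosen plan sets against it one catalytic step that fixes both centres.

Key step: step 16

Assumption: Rh2(S-PTTL)4 is taken to induce the configuration drawn for 10; if a test reaction shows the opposite sense, the mirror-image catalyst is used with no other change. For the pipecolic acid-derived N,N'-dioxide ligand, a test reaction settles which enantiomer gives 21.

## Route

Step 1
Reactants: 1 4-bromo-2-methoxyphenol
Product: 2 4-bromo-2-iodo-6-methoxyphenol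
Conditions: I2, KI, NaHCO3, H2O/THF, 0 °C → rt
Reagents that add atoms: iodine, II
Why: Electrophilic aromatic iodination of a phenol under weakly basic conditions; the para position is blocked by bromine, so iodine should enter the one free position ortho to the hydroxyl.

Step 2
Reactants: 3 [4-(benzyloxy)-3-methoxyphenyl]methanol
Product: 4 1-(benzyloxy)-4-(chloromethyl)-2-methoxybenzene
Conditions: SOCl2, CH2Cl2, 0 °C → rt
Reagents that add atoms: thionyl chloride, O=S(Cl)Cl
Why: Deoxychlorination of an activated benzylic alcohol through its chlorosulfite; the chloride is used without storage.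

Step 3
Reactants: 2 4-bromo-2-iodo-6-methoxyphenol; 4 1-(benzyloxy)-4-(chloromethyl)-2-methoxybenzene
Product: 5 2-{[4-(benzyloxy)-3-methoxyphenyl]methoxy}-5-bromo-1-iodo-3-methoxybenzene
Conditions: K2CO3, Bu4NI (cat.), DMF, 40 °C
Reagents that add atoms: none
Why: Williamson ether synthesis; the acidic, doubly ortho-substituted phenoxide is alkylated by a reactive primary benzylic chloride.

Step 4
Reactants: 5 2-{[4-(benzyloxy)-3-methoxyphenyl]methoxy}-5-bromo-1-iodo-3-methoxybenzene
Product: 7 methyl 2-(2-{[4-(benzyloxy)-3-methoxyphenyl]methoxy}-5-bromo-3-methoxyphenyl)-2-oxoacetate, via arylmagnesium chloride 6 (not isolated)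
Conditions: i-PrMgCl·LiCl, THF, –40 °C; then added to (CO2Me)2 (3 equiv), THF, –78 → 0 °C
Reagents that add atoms: dimethyl oxalate, COC(=O)C(=O)OC
Why: Iodine–magnesium exchange is selective for C–I over C–Br at low temperature; acylation of the aryl Grignard reagent by excess oxalate should stop at the keto ester because the magnesium hemiketal persists until the quench.

Step 5
Reactants: 7 methyl 2-(2-{[4-(benzyloxy)-3-methoxyphenyl]methoxy}-5-bromo-3-methoxyphenyl)-2-oxoacetate
Product: 9 methyl 2-(2-{[4-(benzyloxy)-3-methoxyphenyl]methoxy}-5-bromo-3-methoxyphenyl)-2-diazoacetate, via N-tosylhydrazone 8 (not isolated)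
Conditions: TsNHNH2, MeOH, 50 °C; evaporate; then DBU, CH2Cl2, 0 °C → rt
Reagents that add atoms: p-toluenesulfonyl hydrazide, Cc1ccc(S(=O)(=O)NN)cc1
Why: Condensation to the tosylhydrazone and base-induced loss of sulfinate (Bamford–Stevens-type diazo formation) is a standard entry to aryl diazoacetates; no acid is present that could cleave the dialkoxybenzyl ether.

Step 6
Reactants: 9 methyl 2-(2-{[4-(benzyloxy)-3-methoxyphenyl]methoxy}-5-bromo-3-methoxyphenyl)-2-diazoacetate
Product: 10 methyl (2R,3S)-2-[4-(benzyloxy)-3-methoxyphenyl]-5-bromo-7-methoxy-2,3-dihydro-1-benzofuran-3-carboxylate (cis)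
Conditions: Rh2(S-PTTL)4 (1 mol %), toluene, –60 °C
Reagents that add atoms: none
Why: Intramolecular 1,5 C–H insertion of a donor/acceptor carbenoid of divalent rhodium into the benzylic ether C–H bond, which is activated by the ether oxygen and the alkoxyaryl ring; the concerted insertion closes the five-membered ring and should give the cis ester kinetically, and the chiral carboxylate ligands choose between the two enantiotopic benzylic hydrogens, which sets C2' and C3' together.

Step 7
Reactants: 10 methyl (2R,3S)-2-[4-(benzyloxy)-3-methoxyphenyl]-5-bromo-7-methoxy-2,3-dihydro-1-benzofuran-3-carboxylate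
Product: 11 {(2R,3R)-2-[4-(benzyloxy)-3-methoxyphenyl]-5-bromo-7-methoxy-2,3-dihydro-1-benzofuran-3-yl}methanol
Conditions: i-Bu2AlH, CH2Cl2, –78 → –40 °C; aq potassium sodium tartrate
Reagents that add atoms: none
Why: Ester reduction by a non-basic aluminium hydride at low temperature, so the epimerisable C3' is not enolised before it becomes a carbinol-bearing carbon; the aryl bromide is inert.

Step 8
Reactants: 11 {(2R,3R)-2-[4-(benzyloxy)-3-methoxyphenyl]-5-bromo-7-methoxy-2,3-dihydro-1-benzofuran-3-yl}methanol
Product: 12 tert-butyl({(2R,3R)-2-[4-(benzyloxy)-3-methoxyphenyl]-5-bromo-7-methoxy-2,3-dihydro-1-benzofuran-3-yl}methoxy)dimethylsilane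
Conditions: TBSCl, imidazole, DMF, rt
Reagents that add atoms: tert-butyldimethylsilyl chloride, CC(C)(C)[Si](C)(C)Cl
Why: Standard silylation of a primary alcohol; the silyl ether tolerates the organometallic and hydride steps that follow.

Step 9
Reactants: 12 tert-butyl({(2R,3R)-2-[4-(benzyloxy)-3-methoxyphenyl]-5-bromo-7-methoxy-2,3-dihydro-1-benzofuran-3-yl}methoxy)dimethylsilane
Product: 14 (2R,3R)-2-[4-(benzyloxy)-3-methoxyphenyl]-3-{[(tert-butyldimethylsilyl)oxy]methyl}-7-methoxy-2,3-dihydro-1-benzofuran-5-carbaldehyde, via aryllithium 13 (not isolated)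
Conditions: n-BuLi, THF, –78 °C; then DMF, –78 → 0 °C
Reagents that add atoms: N,N-dimethylformamide, CN(C)C=O
Why: Bromine–lithium exchange followed by formylation with DMF; at –78 °C the exchange should outrun deprotonation at the benzylic ring positions.

Step 10
Reactants: 15 2-[(tert-butyldimethylsilyl)oxy]acetaldehyde; 16 methyl acrylate
Product: 17 methyl 4-[(tert-butyldimethylsilyl)oxy]-3-hydroxy-2-methylidenebutanoate (racemic)
Conditions: DABCO (0.3 equiv), 16 (excess), rt
Reagents that add atoms: none
Why: Morita–Baylis–Hillman reaction; α-alkoxy aldehydes are reactive acceptors, and the carbinol stereocentre is lost again in step 12.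

Step 11
Reactants: 17 methyl 4-[(tert-butyldimethylsilyl)oxy]-3-hydroxy-2-methylidenebutanoate
Product: 18 methyl 3-(acetyloxy)-4-[(tert-butyldimethylsilyl)oxy]-2-methylidenebutanoate (racemic)
Conditions: Ac2O, pyridine, DMAP (cat.), CH2Cl2, 0 °C
Reagents that add atoms: acetic anhydride, CC(=O)OC(C)=O
Why: Acylation of the secondary allylic alcohol to install the leaving group for the SN2' step.

Step 12
Reactants: 18 methyl 3-(acetyloxy)-4-[(tert-butyldimethylsilyl)oxy]-2-methylidenebutanoate
Product: 19 methyl (2E)-4-[(tert-butyldimethylsilyl)oxy]-2-[(4,4,5,5-tetramethyl-1,3,2-dioxaborolan-2-yl)methyl]but-2-enoate (CH2OTBS cis to CH2B, trans to the ester)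
Conditions: B2pin2, CuCl (10 mol %), LiCl, KOAc, DMF, rt
Reagents that add atoms: bis(pinacolato)diboron, CC1(C)OB(B2OC(C)(C)C(C)(C)O2)OC1(C)C
Why: Copper-catalysed SN2' borylation of a Morita–Baylis–Hillman acetate (conjugate addition of the boryl–copper species, then β-acetoxy elimination); the elimination should place the C3 substituent trans to the ester, as is usual for addition–elimination on these acetates.

Step 13
Reactants: 14 (2R,3R)-2-[4-(benzyloxy)-3-methoxyphenyl]-3-{[(tert-butyldimethylsilyl)oxy]methyl}-7-methoxy-2,3-dihydro-1-benzofuran-5-carbaldehyde; 19 methyl (2E)-4-[(tert-butyldimethylsilyl)oxy]-2-[(4,4,5,5-tetramethyl-1,3,2-dioxaborolan-2-yl)methyl]but-2-enoate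
Product: 21 (4R,5R)-5-{(2R,3R)-2-[4-(benzyloxy)-3-methoxyphenyl]-3-{[(tert-butyldimethylsilyl)oxy]methyl}-7-methoxy-2,3-dihydro-1-benzofuran-5-yl}-4-{[(tert-butyldimethylsilyl)oxy]methyl}-3-methylideneoxolan-2-one (cis), via syn pinacol borate 20 (not isolated)
Conditions: 19 (1.5 equiv), Al(OTf)3 (10 mol %), N,N'-dioxide ligand from pipecolic acid (2,6-diisopropylanilide arms, propane-1,3-diyl tether; 10 mol %, one enantiomer), CH2Cl2, 30 °C
Reagents that add atoms: none
Why: Carbonyl allylboration through a closed six-membered chair transition state, with the aldehyde aryl group equatorial and the CH2OTBS group (cis to the boron-bearing carbon) axial, gives the syn borate 20, which lactonises in the flask to the cis lactone. Chiral N,N'-dioxide–Al(OTf)3 Lewis acids are a catalyst class used for tandem allylboration–lactonisation of aromatic aldehydes with 2-(alkoxycarbonyl)allylboronates; here the ligand enantiomer is chosen to direct the allyl group to the Re face of the aldehyde, which sets C2 as R and, through the chair, C3 as R.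

Step 14
Reactants: 1 4-bromo-2-methoxyphenol
Product: 22 1-(benzyloxy)-4-bromo-2-methoxybenzene
Conditions: BnBr, K2CO3, acetone, reflux
Reagents that add atoms: benzyl bromide, BrCc1ccccc1
Why: Williamson benzylation of the phenol.

Step 15
Reactants: 22 1-(benzyloxy)-4-bromo-2-methoxybenzene
Product: 23 [4-(benzyloxy)-3-methoxyphenyl]magnesium bromide (THF solution, titrated and used directly)
Conditions: Mg turnings, I2 (cat.), THF, 40 °C
Reagents that add atoms: magnesium, [Mg]
Why: Grignard formation by oxidative insertion of magnesium into the aryl C–Br bond; the benzyl ether is inert.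

Step 16
Reactants: 21 (4R,5R)-5-{(2R,3R)-2-[4-(benzyloxy)-3-methoxyphenyl]-3-{[(tert-butyldimethylsilyl)oxy]methyl}-7-methoxy-2,3-dihydro-1-benzofuran-5-yl}-4-{[(tert-butyldimethylsilyl)oxy]methyl}-3-methylideneoxolan-2-one; 23 [4-(benzyloxy)-3-methoxyphenyl]magnesium bromide
Product: 25 (3S,4R,5R)-3-{[4-(benzyloxy)-3-methoxyphenyl]methyl}-5-{(2R,3R)-2-[4-(benzyloxy)-3-methoxyphenyl]-3-{[(tert-butyldimethylsilyl)oxy]methyl}-7-methoxy-2,3-dihydro-1-benzofuran-5-yl}-4-{[(tert-butyldimethylsilyl)oxy]methyl}-3-hydroxyoxolan-2-one, via bromomagnesium enolate 24 (not isolated)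
Conditions: 23 (1.4 equiv), CuBr·SMe2 (15 mol %), THF, –78 → –40 °C; then 2-(phenylsulfonyl)-3-phenyloxaziridine (2.5 equiv), –78 → –20 °C; aq NH4Cl
Reagents that add atoms: 2-(phenylsulfonyl)-3-phenyloxaziridine, O=S(=O)(N1OC1c1ccccc1)c1ccccc1
Why: The arylcopper species formed from 23 and catalytic CuBr·SMe2 adds 1,4 to the exocyclic methylene of 21 (C7''–aryl bond) and leaves the planar bromomagnesium enolate 24, in which C4 is trigonal. The enolate carbon then attacks the oxaziridine oxygen with N–O cleavage (C4–O bond), and the adduct collapses to the sulfonylimine and the magnesium alkoxide of 25. The closest known reaction type is copper-catalysed conjugate addition of Grignard reagents to α-methylene-γ-butyrolactones with trapping of the enolate by an N-sulfonyloxaziridine, together with the anti-selective hydroxylation of β-substituted butyrolactone enolates. No ring is closed. The one new stereocentre, C4, is controlled by the ring: the C3 silyloxymethyl group and the C2 aryl group lie on the same face of the enolate, so oxygen should be delivered to the opposite face, which leaves the new benzyl group cis to both and C4 as S. The step needs 1,4- over 1,2-addition, which the copper catalyst and low temperature secure, and it needs oxidation to outrun protonation, which is secured by adding excess oxidant at –78 °C before any quench.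

Step 17
Reactants: 25 (3S,4R,5R)-3-{[4-(benzyloxy)-3-methoxyphenyl]methyl}-5-{(2R,3R)-2-[4-(benzyloxy)-3-methoxyphenyl]-3-{[(tert-butyldimethylsilyl)oxy]methyl}-7-methoxy-2,3-dihydro-1-benzofuran-5-yl}-4-{[(tert-butyldimethylsilyl)oxy]methyl}-3-hydroxyoxolan-2-one
Product: 26 (2S,3R,4R)-2-{[4-(benzyloxy)-3-methoxyphenyl]methyl}-4-{(2R,3R)-2-[4-(benzyloxy)-3-methoxyphenyl]-3-{[(tert-butyldimethylsilyl)oxy]methyl}-7-methoxy-2,3-dihydro-1-benzofuran-5-yl}-3-{[(tert-butyldimethylsilyl)oxy]methyl}butane-1,2,4-triol
Conditions: LiBH4, THF, 0 °C → rt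
Reagents that add atoms: none
Why: Hydride reduction of the lactone to the diol; LiBH4 spares silyl and benzyl ethers and breaks no bond at a stereocentre.

Step 18
Reactants: 26 (2S,3R,4R)-2-{[4-(benzyloxy)-3-methoxyphenyl]methyl}-4-{(2R,3R)-2-[4-(benzyloxy)-3-methoxyphenyl]-3-{[(tert-butyldimethylsilyl)oxy]methyl}-7-methoxy-2,3-dihydro-1-benzofuran-5-yl}-3-{[(tert-butyldimethylsilyl)oxy]methyl}butane-1,2,4-triol
Product: 28 (3S,4R,5R)-3-{[4-(benzyloxy)-3-methoxyphenyl]methyl}-5-{(2R,3R)-2-[4-(benzyloxy)-3-methoxyphenyl]-3-{[(tert-butyldimethylsilyl)oxy]methyl}-7-methoxy-2,3-dihydro-1-benzofuran-5-yl}-4-{[(tert-butyldimethylsilyl)oxy]methyl}oxolan-3-ol, via primary tosylate 27 (not isolated)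
Conditions: TsCl (1.2 equiv), pyridine, DMAP (cat.), 0 → 45 °C
Reagents that add atoms: none
Why: Selective sulfonylation of the only primary alcohol, then 5-exo-tet Williamson-type closure by the neutral C2 hydroxyl, helped by the fully substituted C4. The C2–O bond is never broken, so the cis relation of C2 and C3 is kept, and the neutral tertiary hydroxyl should not close an oxirane in the absence of a strong base.

Step 19
Reactants: 28 (3S,4R,5R)-3-{[4-(benzyloxy)-3-methoxyphenyl]methyl}-5-{(2R,3R)-2-[4-(benzyloxy)-3-methoxyphenyl]-3-{[(tert-butyldimethylsilyl)oxy]methyl}-7-methoxy-2,3-dihydro-1-benzofuran-5-yl}-4-{[(tert-butyldimethylsilyl)oxy]methyl}oxolan-3-ol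
Product: 29 (3S,4R,5R)-3-{[4-(benzyloxy)-3-methoxyphenyl]methyl}-5-{(2R,3R)-2-[4-(benzyloxy)-3-methoxyphenyl]-3-(hydroxymethyl)-7-methoxy-2,3-dihydro-1-benzofuran-5-yl}-4-(hydroxymethyl)oxolan-3-ol
Conditions: Bu4NF, THF, 0 °C → rt
Reagents that add atoms: none
Why: Fluoride cleavage of both silyl ethers; the phenols are still benzylated, so no phenoxide can open a benzylic ether.

Step 20
Reactants: 29 (3S,4R,5R)-3-{[4-(benzyloxy)-3-methoxyphenyl]methyl}-5-{(2R,3R)-2-[4-(benzyloxy)-3-methoxyphenyl]-3-(hydroxymethyl)-7-methoxy-2,3-dihydro-1-benzofuran-5-yl}-4-(hydroxymethyl)oxolan-3-ol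
Product: 30 (3S,4R,5R)-3-[(4-hydroxy-3-methoxyphenyl)methyl]-5-[(2R,3R)-2-(4-hydroxy-3-methoxyphenyl)-3-(hydroxymethyl)-7-methoxy-2,3-dihydro-1-benzofuran-5-yl]-4-(hydroxymethyl)oxolan-3-ol (CNP0284796.1)
Conditions: H2 (1 atm), Pd/C, EtOAc/MeOH, rt
Reagents that add atoms: none
Why: Hydrogenolysis of the two primary benzyl aryl ethers under neutral conditions; at ambient pressure and with short contact the more hindered secondary benzylic C–O bonds inside the two rings should survive.

## Compound list

1 | 4-bromo-2-methoxyphenol | COc1cc(Br)ccc1O | starting material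
2 | 4-bromo-2-iodo-6-methoxyphenol | COc1cc(Br)cc(I)c1O | intermediate
3 | [4-(benzyloxy)-3-methoxyphenyl]methanol | COc1cc(CO)ccc1OCc1ccccc1 | starting material
4 | 1-(benzyloxy)-4-(chloromethyl)-2-methoxybenzene | COc1cc(CCl)ccc1OCc1ccccc1 | intermediate
5 | 2-{[4-(benzyloxy)-3-methoxyphenyl]methoxy}-5-bromo-1-iodo-3-methoxybenzene | COc1cc(Br)cc(I)c1OCc1ccc(OCc2ccccc2)c(OC)c1 | intermediate
6 | (2-{[4-(benzyloxy)-3-methoxyphenyl]methoxy}-5-bromo-3-methoxyphenyl)magnesium chloride | COc1cc(Br)cc([Mg]Cl)c1OCc1ccc(OCc2ccccc2)c(OC)c1 | intermediate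
7 | methyl 2-(2-{[4-(benzyloxy)-3-methoxyphenyl]methoxy}-5-bromo-3-methoxyphenyl)-2-oxoacetate | COC(=O)C(=O)c1cc(Br)cc(OC)c1OCc1ccc(OCc2ccccc2)c(OC)c1 | intermediate
8 | N-tosylhydrazone of 7 | COC(=O)C(=NNS(=O)(=O)c1ccc(C)cc1)c1cc(Br)cc(OC)c1OCc1ccc(OCc2ccccc2)c(OC)c1 | intermediate
9 | methyl 2-(2-{[4-(benzyloxy)-3-methoxyphenyl]methoxy}-5-bromo-3-methoxyphenyl)-2-diazoacetate | COC(=O)C(=[N+]=[N-])c1cc(Br)cc(OC)c1OCc1ccc(OCc2ccccc2)c(OC)c1 | intermediate
10 | methyl (2R,3S)-2-[4-(benzyloxy)-3-methoxyphenyl]-5-bromo-7-methoxy-2,3-dihydro-1-benzofuran-3-carboxylate (cis) | Brc1cc(OC)c2c(c1)[C@H](C(=O)OC)[C@H](c1ccc(OCc3ccccc3)c(OC)c1)O2 | intermediate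
11 | {(2R,3R)-2-[4-(benzyloxy)-3-methoxyphenyl]-5-bromo-7-methoxy-2,3-dihydro-1-benzofuran-3-yl}methanol | Brc1cc(OC)c2c(c1)[C@H](CO)[C@H](c1ccc(OCc3ccccc3)c(OC)c1)O2 | intermediate
12 | tert-butyldimethylsilyl ether of 11 | Brc1cc(OC)c2c(c1)[C@H](CO[Si](C)(C)C(C)(C)C)[C@H](c1ccc(OCc3ccccc3)c(OC)c1)O2 | intermediate
13 | 5-lithio derivative of 12 | [Li]c1cc(OC)c2c(c1)[C@H](CO[Si](C)(C)C(C)(C)C)[C@H](c1ccc(OCc3ccccc3)c(OC)c1)O2 | intermediate
14 | (2R,3R)-2-[4-(benzyloxy)-3-methoxyphenyl]-3-{[(tert-butyldimethylsilyl)oxy]methyl}-7-methoxy-2,3-dihydro-1-benzofuran-5-carbaldehyde | O=Cc1cc(OC)c2c(c1)[C@H](CO[Si](C)(C)C(C)(C)C)[C@H](c1ccc(OCc3ccccc3)c(OC)c1)O2 | intermediate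
15 | 2-[(tert-butyldimethylsilyl)oxy]acetaldehyde | CC(C)(C)[Si](C)(C)OCC=O | starting material
16 | methyl acrylate | C=CC(=O)OC | starting material
17 | methyl 4-[(tert-butyldimethylsilyl)oxy]-3-hydroxy-2-methylidenebutanoate (racemic) | C=C(C(=O)OC)C(O)CO[Si](C)(C)C(C)(C)C | intermediate
18 | methyl 3-(acetyloxy)-4-[(tert-butyldimethylsilyl)oxy]-2-methylidenebutanoate (racemic) | C=C(C(=O)OC)C(OC(C)=O)CO[Si](C)(C)C(C)(C)C | intermediate
19 | methyl (2E)-4-[(tert-butyldimethylsilyl)oxy]-2-[(4,4,5,5-tetramethyl-1,3,2-dioxaborolan-2-yl)methyl]but-2-enoate | COC(=O)/C(CB1OC(C)(C)C(C)(C)O1)=C/CO[Si](C)(C)C(C)(C)C | intermediate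
20 | methyl (3R,4R)-3-{[(tert-butyldimethylsilyl)oxy]methyl}-2-methylidene-4-[(4,4,5,5-tetramethyl-1,3,2-dioxaborolan-2-yl)oxy]-4-(dihydrobenzofuran-5-yl of 14)butanoate (syn) | COC(=O)C(=C)[C@H](CO[Si](C)(C)C(C)(C)C)[C@@H](OB1OC(C)(C)C(C)(C)O1)c1cc(OC)c2c(c1)[C@H](CO[Si](C)(C)C(C)(C)C)[C@H](c1ccc(OCc3ccccc3)c(OC)c1)O2 | intermediate
21 | (4R,5R)-5-{(2R,3R)-2-[4-(benzyloxy)-3-methoxyphenyl]-3-{[(tert-butyldimethylsilyl)oxy]methyl}-7-methoxy-2,3-dihydro-1-benzofuran-5-yl}-4-{[(tert-butyldimethylsilyl)oxy]methyl}-3-methylideneoxolan-2-one | C=C1C(=O)O[C@@H](c2cc(OC)c3c(c2)[C@H](CO[Si](C)(C)C(C)(C)C)[C@H](c2ccc(OCc4ccccc4)c(OC)c2)O3)[C@H]1CO[Si](C)(C)C(C)(C)C | intermediate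
22 | 1-(benzyloxy)-4-bromo-2-methoxybenzene | COc1cc(Br)ccc1OCc1ccccc1 | intermediate
23 | [4-(benzyloxy)-3-methoxyphenyl]magnesium bromide | COc1cc([Mg]Br)ccc1OCc1ccccc1 | intermediate
24 | bromomagnesium enolate of the 3-{[4-(benzyloxy)-3-methoxyphenyl]methyl} lactone (C4 trigonal) | COc1cc(CC2=C(O[Mg]Br)O[C@@H](c3cc(OC)c4c(c3)[C@H](CO[Si](C)(C)C(C)(C)C)[C@H](c3ccc(OCc5ccccc5)c(OC)c3)O4)[C@H]2CO[Si](C)(C)C(C)(C)C)ccc1OCc1ccccc1 | intermediate
25 | (3S,4R,5R)-3-{[4-(benzyloxy)-3-methoxyphenyl]methyl}-5-{(2R,3R)-dihydrobenzofuran-5-yl as in 21}-4-{[(tert-butyldimethylsilyl)oxy]methyl}-3-hydroxyoxolan-2-one | COc1cc(C[C@@]2(O)C(=O)O[C@@H](c3cc(OC)c4c(c3)[C@H](CO[Si](C)(C)C(C)(C)C)[C@H](c3ccc(OCc5ccccc5)c(OC)c3)O4)[C@H]2CO[Si](C)(C)C(C)(C)C)ccc1OCc1ccccc1 | intermediate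
26 | (2S,3R,4R)-2-{[4-(benzyloxy)-3-methoxyphenyl]methyl}-4-{(2R,3R)-dihydrobenzofuran-5-yl as in 21}-3-{[(tert-butyldimethylsilyl)oxy]methyl}butane-1,2,4-triol | COc1cc(C[C@@](O)(CO)[C@H](CO[Si](C)(C)C(C)(C)C)[C@@H](O)c2cc(OC)c3c(c2)[C@H](CO[Si](C)(C)C(C)(C)C)[C@H](c2ccc(OCc4ccccc4)c(OC)c2)O3)ccc1OCc1ccccc1 | intermediate
27 | 1-O-(4-methylbenzenesulfonyl) derivative of 26 | COc1cc(C[C@@](O)(COS(=O)(=O)c2ccc(C)cc2)[C@H](CO[Si](C)(C)C(C)(C)C)[C@@H](O)c2cc(OC)c3c(c2)[C@H](CO[Si](C)(C)C(C)(C)C)[C@H](c2ccc(OCc4ccccc4)c(OC)c2)O3)ccc1OCc1ccccc1 | intermediate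
28 | (3S,4R,5R)-3-{[4-(benzyloxy)-3-methoxyphenyl]methyl}-5-{(2R,3R)-dihydrobenzofuran-5-yl as in 21}-4-{[(tert-butyldimethylsilyl)oxy]methyl}oxolan-3-ol | COc1cc(C[C@@]2(O)CO[C@@H](c3cc(OC)c4c(c3)[C@H](CO[Si](C)(C)C(C)(C)C)[C@H](c3ccc(OCc5ccccc5)c(OC)c3)O4)[C@H]2CO[Si](C)(C)C(C)(C)C)ccc1OCc1ccccc1 | intermediate
29 | (3S,4R,5R)-3-{[4-(benzyloxy)-3-methoxyphenyl]methyl}-5-{(2R,3R)-2-[4-(benzyloxy)-3-methoxyphenyl]-3-(hydroxymethyl)-7-methoxy-2,3-dihydro-1-benzofuran-5-yl}-4-(hydroxymethyl)oxolan-3-ol | COc1cc(C[C@@]2(O)CO[C@@H](c3cc(OC)c4c(c3)[C@H](CO)[C@H](c3ccc(OCc5ccccc5)c(OC)c3)O4)[C@H]2CO)ccc1OCc1ccccc1 | intermediate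
30 | (3S,4R,5R)-3-[(4-hydroxy-3-methoxyphenyl)methyl]-5-[(2R,3R)-2-(4-hydroxy-3-methoxyphenyl)-3-(hydroxymethyl)-7-methoxy-2,3-dihydro-1-benzofuran-5-yl]-4-(hydroxymethyl)oxolan-3-ol | COc1cc(C[C@@]2(O)CO[C@@H](c3cc(OC)c4c(c3)[C@H](CO)[C@H](c3ccc(O)c(OC)c3)O4)[C@H]2CO)ccc1O | target

## Step count and least certain steps

Total: 20 steps. Longest linear sequence: 14 steps (1, 3 to 9, 13, 16 to 20).

**Step 16 (key step).** The most likely failure is incomplete oxygen transfer. The aggregated magnesium enolate may react slowly with the oxaziridine and be protonated on work-up, or it may add to the sulfonylimine that is released. The Grignard reagent may also deprotonate C3 of 21 and isomerise the double bond into the ring. Fallback: the two bond formations are separated. From 21, the same copper-catalysed addition is quenched with NH4Cl to give the 3-{[4-(benzyloxy)-3-methoxyphenyl]methyl} lactone F1, whose C4 configuration does not matter. The potassium enolate is then formed with KHMDS in THF at –78 °C and oxidised with (camphorsulfonyl)oxaziridine. That imine by-product is inert, and the approach of the oxidant anti to the β-substituent is known for such lactone enolates. The route is rejoined at 25.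

**Step 13.** Two processes threaten it. The catalyst may control the aldehyde face poorly, since the stereocentres of 14 are remote and give no help. The Lewis acid may also ionise the benzylic C2–O bond of the electron-rich cis lactone and drift it to trans. Fallback: from 14 and 19, the allylboration is run without any catalyst in toluene at 80 to 90 °C. The closed transition state still gives only cis lactones and no acid is present. Compound 21 is then separated by preparative HPLC from the (4S,5S) diastereomeric lactone F2, at the cost of half the aldehyde. The route is rejoined at 21.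

**Step 18.** Ring closure may take the wrong course. The tertiary C4 hydroxyl could close onto C5 to an oxirane, or the benzylic C2 hydroxyl could be sulfonylated and ionise, with loss of the C2 configuration. Fallback: from 25, the triol is bypassed. i-Bu2AlH at –78 °C gives the lactol F3, and Et3SiH with BF3·OEt2 in CH2Cl2 at –78 °C removes the anomeric hydroxyl through the C5 oxocarbenium ion. O1–C2 is never broken, and the low temperature is needed to keep the benzylic ethers from ionising. The route is rejoined at 28.

**Step 6.** The enantioselectivity may be lower than on simpler substrates, because the methoxy group ortho to the benzylic ether changes its conformation in the carbenoid. The cis ester may also epimerise on handling. Fallback: enantiomeric purity is taken from a resolution. Alcohol 11 of insufficient purity is esterified with (S)-naproxen (DCC, DMAP) to the (S)-naproxen ester of 11 F4 and the (S)-naproxen ester of the enantiomeric alcohol F5. F4 is separated by crystallisation or chromatography and cleaved with LiOH in THF/H2O. The route is rejoined at 11.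

## Further compounds

F1 | step 16 | (4R,5R)-3-{[4-(benzyloxy)-3-methoxyphenyl]methyl}-5-{(2R,3R)-dihydrobenzofuran-5-yl as in 21}-4-{[(tert-butyldimethylsilyl)oxy]methyl}oxolan-2-one (C3 epimer mixture) | COc1cc(CC2C(=O)O[C@@H](c3cc(OC)c4c(c3)[C@H](CO[Si](C)(C)C(C)(C)C)[C@H](c3ccc(OCc5ccccc5)c(OC)c3)O4)[C@H]2CO[Si](C)(C)C(C)(C)C)ccc1OCc1ccccc1
F2 | step 13 | (4S,5S) diastereomer of lactone 21 | C=C1C(=O)O[C@H](c2cc(OC)c3c(c2)[C@H](CO[Si](C)(C)C(C)(C)C)[C@H](c2ccc(OCc4ccccc4)c(OC)c2)O3)[C@@H]1CO[Si](C)(C)C(C)(C)C
F3 | step 18 | lactol (oxolane-2,3-diol, anomer mixture) from 25 | COc1cc(C[C@@]2(O)C(O)O[C@@H](c3cc(OC)c4c(c3)[C@H](CO[Si](C)(C)C(C)(C)C)[C@H](c3ccc(OCc5ccccc5)c(OC)c3)O4)[C@H]2CO[Si](C)(C)C(C)(C)C)ccc1OCc1ccccc1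
F4 | step 6 | (S)-naproxen ester of 11 | Brc1cc(OC)c2c(c1)[C@H](COC(=O)[C@@H](C)c1ccc3cc(OC)ccc3c1)[C@H](c1ccc(OCc3ccccc3)c(OC)c1)O2
F5 | step 6 | (S)-naproxen ester of the (2S,3S) enantiomer of 11 | Brc1cc(OC)c2c(c1)[C@@H](COC(=O)[C@@H](C)c1ccc3cc(OC)ccc3c1)[C@@H](c1ccc(OCc3ccccc3)c(OC)c1)O2
A1 | alternative 1 | (1S,2R)-2-(5-bromo-2-hydroxy-3-methoxyphenyl)-3-[(tert-butyldimethylsilyl)oxy]-1-{3-methoxy-4-[(4-methylbenzenesulfonyl)oxy]phenyl}propan-1-ol (syn) | COc1cc(Br)cc([C@H](CO[Si](C)(C)C(C)(C)C)[C@H](O)c2ccc(OS(=O)(=O)c3ccc(C)cc3)c(OC)c2)c1O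
A2 | alternative 1 | 4-[(2R,3R)-5-bromo-3-{[(tert-butyldimethylsilyl)oxy]methyl}-7-methoxy-2,3-dihydro-1-benzofuran-2-yl]-2-methoxyphenyl 4-methylbenzenesulfonate (cis) | Brc1cc(OC)c2c(c1)[C@H](CO[Si](C)(C)C(C)(C)C)[C@H](c1ccc(OS(=O)(=O)c3ccc(C)cc3)c(OC)c1)O2
A3 | alternative 2 | aryl diazoacetate on ring B of the protected oxolane (C4 triethylsilyl ether) | COc1cc(C[C@@]2(O[Si](CC)(CC)CC)CO[C@@H](c3cc(OC)c(OCc4ccc(OCc5ccccc5)c(OC)c4)c(C(=[N+]=[N-])C(=O)OC)c3)[C@H]2CO[Si](C)(C)C(C)(C)C)ccc1OCc1ccccc1
A4 | alternative 2 | cis-dihydrobenzofuran-3-carboxylate on the protected oxolane | COc1cc(C[C@@]2(O[Si](CC)(CC)CC)CO[C@@H](c3cc(OC)c4c(c3)[C@H](C(=O)OC)[C@H](c3ccc(OCc5ccccc5)c(OC)c3)O4)[C@H]2CO[Si](C)(C)C(C)(C)C)ccc1OCc1ccccc1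
A5 | alternative 3 | (2S)-2-[4-(benzyloxy)-3-methoxyphenyl]-6-bromo-3-diazo-8-methoxy-2,3-dihydro-4H-chromen-4-one | O=C1C(=[N+]=[N-])[C@H](c2ccc(OCc3ccccc3)c(OC)c2)Oc2c(OC)cc(Br)cc21
A6 | alternative 3 | methyl (2R,3S)-2-[4-(benzyloxy)-3-methoxyphenyl]-5-bromo-7-methoxy-2,3-dihydro-1-benzofuran-3-carboxylate (identical with 10) | Brc1cc(OC)c2c(c1)[C@H](C(=O)OC)[C@H](c1ccc(OCc3ccccc3)c(OC)c1)O2
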